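**Strategy.** In chroman numbering the target is a carbocyclic ring A fused to lactone ring B (O1, C2, C3, C4, C4a, C8a). Carbonyl C2 is a lone carbon between O1 and C3, so it is excised as carbon monoxide, leaving a 2-(1-phenylvinyl)phenol whose alkene carbons become C4 and C3. One enantioselective palladium-hydride cyclocarbonylation delivers hydrogen to C4, forms C2–C3 and C2–O1, and closes ring B with the (S)-C4 stereocentre. The precursor is a phloroglucinol-derived 1,1-diarylethene with one free ortho hydroxyl and two benzyl ethers, later removed by neutral hydrogenolysis. C6 acylation and twofold C8 prenylation of ring A complete the target.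

Key step: step 3

Assumption: the sense of induction of the chiral bisphosphine in step 3 cannot be predicted with confidence. DTBM-SEGPHOS is used as the enantiomer that delivers the (4S)-lactone, as established by a first run.

Step 1
Reactants: 1 2,4,6-trihydroxybenzophenone; 2 benzyl bromide
Product: 3 (2,4-bis(benzyloxy)-6-hydroxyphenyl)(phenyl)methanone
Conditions: BnBr (2.05 equiv), K2CO3 (2.2 equiv), DMF, rt
Reagents that add atoms: benzyl bromide, BrCc1ccccc1
Why: Williamson ether synthesis in which the para hydroxyl and one ortho hydroxyl are alkylated while the last ortho hydroxyl stays free because it is locked in a hydrogen bond to the ketone, benzyl being chosen because it tolerates Grignard, acid and CO/H2 conditions and later leaves without acid or base next to the electron-rich ring and the lactone.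

Step 2
Reactants: 3 (2,4-bis(benzyloxy)-6-hydroxyphenyl)(phenyl)methanone; 4 methylmagnesium bromide
Product: 6 3,5-bis(benzyloxy)-2-(1-phenylvinyl)phenol, via tertiary carbinol 5 (not isolated)
Conditions: MeMgBr (3.5 equiv), THF, 0 °C to rt; aq. NH4Cl; crude 5, PPTS (5 mol %), toluene, 40 °C
Reagents that add atoms: methylmagnesium bromide, C[Mg]Br
Why: Grignard addition to a diaryl ketone that cannot enolise (the first equivalent is consumed by the phenol), followed by acid-catalysed E1 dehydration of the readily ionised, doubly benzylic ortho-hydroxy carbinol, whose only β-hydrogens sit on the new methyl group, so a single alkene can form.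

Step 3
Reactants: 6 3,5-bis(benzyloxy)-2-(1-phenylvinyl)phenol; 7 carbon monoxide
Product: 8 (S)-5,7-bis(benzyloxy)-4-phenylchroman-2-one
Conditions: Pd(OAc)2 (5 mol %), DTBM-SEGPHOS (6 mol %, ligand antipode chosen for 4S), CO/H2 (1:1, 40 bar), toluene, 80 °C
Reagents that add atoms: carbon monoxide, [C-]#[O+]
Why: Proposed new method: a bisphosphine-ligated Pd–H species, generated from Pd(OAc)2 under CO/H2, should add syn across the alkene with hydrogen going to the internal carbon (C4) and palladium to the terminal carbon (C3), because the alternative is a congested tertiary diarylalkyl palladium; CO then inserts into the C3–Pd bond (new C2–C3 bond) and the ortho hydroxyl captures the acyl palladium (new C2–O1 bond), returning the hydride. The closest known reaction types are the palladium-catalysed cyclocarbonylation of 2-alkenylphenols to 3,4-dihydrocoumarins with achiral bisphosphines and the enantioselective palladium-hydride hydroalkoxycarbonylation of 1,1-disubstituted alkenes. Ring B closes by a 6-exo-trig acyl substitution at C2. The C4 stereocentre is created in the hydropalladation under catalyst control by the chiral bisphosphine, and the substrate helps face discrimination because the doubly ortho-oxygenated aryl ring is twisted out of the alkene plane while the phenyl ring stays conjugated and the free hydroxyl can bind palladium on one side only. The step needs anti-Markovnikov regioselectivity (six- over five-membered lactone), which the 1,1-diaryl substitution secures, and carbonylation over hydrogenation, which the CO pressure favours; only one lactone can form because the second ortho oxygen is benzylated.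

Step 4
Reactants: 8 (S)-5,7-bis(benzyloxy)-4-phenylchroman-2-one
Product: 9 (S)-5,7-dihydroxy-4-phenylchroman-2-one
Conditions: H2 (1 atm), Pd/C (10 wt %), EtOAc, rt
Reagents that add atoms: none
Why: Catalytic hydrogenolysis of the two benzyl aryl ethers is neutral, so the aryl lactone is neither hydrolysed nor transesterified, and C4, which carries no heteroatom, keeps its configuration.

Step 5
Reactants: 10 (R)-2-methylbutanoic acid
Product: 11 (R)-2-methylbutanoyl chloride
Conditions: (COCl)2 (1.05 equiv), DMF (cat.), CH2Cl2, 0 °C to rt; concentrated cold, used at once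
Reagents that add atoms: oxalyl chloride, ClC(=O)C(Cl)=O
Why: Acid chloride formation with oxalyl chloride under Vilsmeier-type DMF catalysis runs without base near room temperature, so no ketene forms and the α-stereocentre should be retained.

Step 6
Reactants: 9 (S)-5,7-dihydroxy-4-phenylchroman-2-one; 11 (R)-2-methylbutanoyl chloride
Product: 12 (S)-5,7-dihydroxy-6-[(R)-2-methylbutanoyl]-4-phenylchroman-2-one
Conditions: 11 (1.05 equiv), AlCl3 (3.5 equiv), CH2Cl2/PhNO2, 0 °C to rt; cold 1 M HCl
Reagents that add atoms: (R)-2-methylbutanoyl chloride, CC[C@@H](C)C(Cl)=O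
Why: Friedel–Crafts acylation of the phloroglucinol-type ring A, in which C6 lies ortho to both aluminium phenoxides (O5 and O7) that can deliver and then chelate the acyl group and para to the lactone oxygen, whereas C8 is ortho to the inductively deactivating acyloxy oxygen, so substitution should favour C6, and the low temperature guards the ketone α-stereocentre against enolisation.

Step 7
Reactants: 12 (S)-5,7-dihydroxy-6-[(R)-2-methylbutanoyl]-4-phenylchroman-2-one; 13 prenyl bromide (1-bromo-3-methylbut-2-ene)
Product: 15 (S)-5-hydroxy-6-[(R)-2-methylbutanoyl]-8,8-bis(3-methylbut-2-en-1-yl)-4-phenyl-3,4-dihydro-2H-chromene-2,7(8H)-dione (the target), via 8-prenyl phenol 14 (not isolated)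
Conditions: LiN(SiMe3)2 (2.0 equiv), THF, −20 °C, then 13 (1.1 equiv), 0 °C; then LiN(SiMe3)2 (1.0 equiv), 13 (1.3 equiv), 0 °C to rt; aq. NH4Cl, then 1 M HCl
Reagents that add atoms: prenyl bromide, CC(C)=CCBr
Why: Twofold C-alkylation of a lithium phenoxide ending in an alkylative dearomatisation: C8 is the only unsubstituted carbon of ring A (ortho to O7, para to O5), so the first prenyl group enters there with rearomatisation and the second, after renewed deprotonation, gives the 8,8-diprenyl dienone, while the lithium counter-ion in THF favours C- over O-alkylation and the hindered amide base, never in excess over the acidic hydroxyls, should leave the lactone, C3 and the ketone α-carbon untouched.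

**Compound list**

1 | 2,4,6-trihydroxybenzophenone | O=C(c1ccccc1)c1c(O)cc(O)cc1O | starting material
2 | benzyl bromide | BrCc1ccccc1 | starting material
3 | (2,4-bis(benzyloxy)-6-hydroxyphenyl)(phenyl)methanone | O=C(c1ccccc1)c1c(O)cc(OCc2ccccc2)cc1OCc1ccccc1 | intermediate
4 | methylmagnesium bromide | C[Mg]Br | starting material
5 | 3,5-bis(benzyloxy)-2-(1-hydroxy-1-phenylethyl)phenol (racemic tertiary carbinol, not isolated) | CC(O)(c1ccccc1)c1c(O)cc(OCc2ccccc2)cc1OCc1ccccc1 | intermediate
6 | 3,5-bis(benzyloxy)-2-(1-phenylvinyl)phenol | C=C(c1ccccc1)c1c(O)cc(OCc2ccccc2)cc1OCc1ccccc1 | intermediate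
7 | carbon monoxide | [C-]#[O+] | starting material
8 | (S)-5,7-bis(benzyloxy)-4-phenylchroman-2-one | c1ccccc1COc1cc(OCc2ccccc2)c2c(c1)OC(=O)C[C@H]2c1ccccc1 | intermediate
9 | (S)-5,7-dihydroxy-4-phenylchroman-2-one | Oc1cc(O)c2c(c1)OC(=O)C[C@H]2c1ccccc1 | intermediate
10 | (R)-2-methylbutanoic acid | CC[C@@H](C)C(=O)O | starting material
11 | (R)-2-methylbutanoyl chloride | CC[C@@H](C)C(Cl)=O | intermediate
12 | (S)-5,7-dihydroxy-6-[(R)-2-methylbutanoyl]-4-phenylchroman-2-one | CC[C@@H](C)C(=O)c1c(O)c2c(OC(=O)C[C@H]2c2ccccc2)cc1O | intermediate
13 | prenyl bromide (1-bromo-3-methylbut-2-ene) | CC(C)=CCBr | starting material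
14 | (S)-5,7-dihydroxy-6-[(R)-2-methylbutanoyl]-8-(3-methylbut-2-en-1-yl)-4-phenylchroman-2-one (not isolated) | CC[C@@H](C)C(=O)c1c(O)c2c(OC(=O)C[C@H]2c2ccccc2)c(CC=C(C)C)c1O | intermediate
15 | (S)-5-hydroxy-6-[(R)-2-methylbutanoyl]-8,8-bis(3-methylbut-2-en-1-yl)-4-phenyl-3,4-dihydro-2H-chromene-2,7(8H)-dione (CNP0311143.1) | CC[C@@H](C)C(=O)C1=C(O)C2=C(OC(=O)C[C@H]2c2ccccc2)C(CC=C(C)C)(CC=C(C)C)C1=O | target

**Step count.** Total: 7 steps. Longest linear sequence: 6 steps (steps 1, 2, 3, 4, 6, 7); step 5 is a one-step side branch.

**Steps most likely to fail**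

Step 3 (proposed new method). The hydropalladation may discriminate the alkene faces poorly, turnover may be slow on the twisted, hindered alkene, and hydrogenation may compete with CO insertion. The fallback uses known chemistry and sets out from 3. A Wittig olefination with ethyl (triphenylphosphoranylidene)acetate in refluxing N,N-diethylaniline, followed in the same pot by lactonisation of the ortho-hydroxy cinnamate, should give 5,7-bis(benzyloxy)-4-phenyl-2H-chromen-2-one F1. Enantioselective conjugate reduction of this 4-arylcoumarin with a CuH catalyst (Cu(OAc)2, the DTBM-SEGPHOS antipode that gives 4S, diethoxymethylsilane kept near one equivalent, t-BuOH, toluene) then comes back to the route at 8. Alkene 6 and carbon monoxide are bypassed.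

Step 6. Positional control between C6 and C8 may be lost during the acylation, and a second acylation may follow. The fallback sets out from 9. Acid-catalysed methanolysis (MeOH, cat. H2SO4, rt, neutralised before concentration) opens the lactone to methyl (S)-3-phenyl-3-(2,4,6-trihydroxyphenyl)propanoate F2, in which the two ring CH positions are equivalent. Friedel–Crafts acylation with 11 (AlCl3, CH2Cl2/PhNO2, 0 °C) can then give only one C-acyl isomer, methyl (S)-3-[2,4,6-trihydroxy-3-((R)-2-methylbutanoyl)phenyl]-3-phenylpropanoate F3. Acid-catalysed relactonisation (TsOH cat., toluene, 80 °C, methanol distilled off) should close through the hydroxyl that is not adjacent to the ketone, which is unchelated and less hindered, and so comes back to the route at 12. Any C8-acylated lactone formed in step 6 opens to the same ester F3 and could be funnelled to 12 in the same way.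

Step 7. O-alkylation may compete with the dearomatising second C-alkylation, and the base may open the aryl lactone. The fallback sets out from 12. Aqueous KOH at 0 °C opens the lactone on purpose to the salt of (S)-3-[2,4,6-trihydroxy-3-((R)-2-methylbutanoyl)phenyl]-3-phenylpropanoic acid F4. This is prenylated twice in the same aqueous medium with 13 at the only free ring carbon, under the classical conditions for geminal C-prenylation of acylphloroglucinols. Acidification should give the dearomatised seco acid (S)-3-[2,6-dihydroxy-5-((R)-2-methylbutanoyl)-3,3-bis(3-methylbut-2-en-1-yl)-4-oxocyclohexa-1,5-dien-1-yl]-3-phenylpropanoic acid F5. Carbodiimide lactonisation (EDC·HCl, CH2Cl2, 0 °C) through the enol hydroxyl that is not chelated to the acyl ketone then comes back to the route at 15.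

**Further compounds**

F1 | step 3 | 5,7-bis(benzyloxy)-4-phenyl-2H-chromen-2-one | O=c1cc(-c2ccccc2)c2c(OCc3ccccc3)cc(OCc3ccccc3)cc2o1
F2 | step 6 | methyl (S)-3-phenyl-3-(2,4,6-trihydroxyphenyl)propanoate | COC(=O)C[C@@H](c1ccccc1)c1c(O)cc(O)cc1O
F3 | step 6 | methyl (S)-3-[2,4,6-trihydroxy-3-((R)-2-methylbutanoyl)phenyl]-3-phenylpropanoate | CC[C@@H](C)C(=O)c1c(O)cc(O)c([C@@H](CC(=O)OC)c2ccccc2)c1O
F4 | step 7 | (S)-3-[2,4,6-trihydroxy-3-((R)-2-methylbutanoyl)phenyl]-3-phenylpropanoic acid | CC[C@@H](C)C(=O)c1c(O)cc(O)c([C@@H](CC(=O)O)c2ccccc2)c1O
F5 | step 7 | (S)-3-[2,6-dihydroxy-5-((R)-2-methylbutanoyl)-3,3-bis(3-methylbut-2-en-1-yl)-4-oxocyclohexa-1,5-dien-1-yl]-3-phenylpropanoic acid | CC[C@@H](C)C(=O)C1=C(O)C(=C(O)C(CC=C(C)C)(CC=C(C)C)C1=O)[C@@H](CC(=O)O)c1ccccc1
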